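Ring B (the δ-lactone) is opened at C4–C4a and O2–C3. A temporary C1′=C2′ double bond in the side chain makes C3 an allyl terminus, so one palladium-catalysed diene heteroannulation can form both bonds. The aryl carbon C4a of a 2-bromobenzoic acid (ring A, carboxyl on C8a) adds to the diene terminus C4, and the carboxylate oxygen then closes on C3 of the π-allyl intermediate under control of a chiral ligand. The precursors are 3,6-bis(benzyloxy)-2-bromobenzoic acid and a (2S,4E)-hepta-4,6-dien-2-yl ester carrying the benzyl-protected (R)-mevalonate. A single final hydrogenation removes the alkene and all three benzyl groups.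

Key step: step 6

Remark: the sense of induction of the chiral ligand in step 6 cannot be predicted with certainty; the enantiomer of t-Bu-PHOX is chosen by a trial run as the one leading to the (3S) lactone 11.

Step 1
Reactants: 1 2-bromobenzene-1,4-diol (bromohydroquinone)
Product: 2 1,4-bis(benzyloxy)-2-bromobenzene
Conditions: BnBr, K2CO3, DMF, 60 °C, N2
Reagents that add atoms: benzyl bromide BrCc1ccccc1
Why: Williamson ether synthesis on both phenoxides; benzyl ethers are chosen because the last step removes them by neutral hydrogenolysis.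

Step 2
Reactants: 2 1,4-bis(benzyloxy)-2-bromobenzene
Product: 4 3,6-bis(benzyloxy)-2-bromobenzoic acid, via aryllithium 3 (not isolated)
Conditions: LiN(i-Pr)2 (LDA), THF, −78 °C; CO2; aq. HCl
Reagents that add atoms: carbon dioxide O=C=O
Why: Directed ortho-metalation removes the ring proton flanked by bromine and a benzyloxy group (the most acidic one), and the aryllithium, kept at −78 °C to avoid benzyne formation, is carboxylated by CO2.

Step 3
Reactants: 5 (2S)-pent-4-yn-2-ol
Product: 7 (2S,4E)-hepta-4,6-dien-2-ol, via alkenylboronate 6 (not isolated)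
Conditions: B2pin2, CuCl (5 mol %), Xantphos (5 mol %), NaOt-Bu (10 mol %), MeOH, THF, rt; then vinyl bromide, Pd(PPh3)4 (3 mol %), aq. KOH, 50 °C, sealed
Reagents that add atoms: bis(pinacolato)diboron CC1(C)OB(OC1(C)C)B1OC(C)(C)C(C)(C)O1 (boron carried only in 6); vinyl bromide C=CBr
Why: Copper-catalysed protoboration adds boron and hydrogen syn across the terminal alkyne with boron on the terminus, and Suzuki–Miyaura coupling with vinyl bromide keeps the E geometry; the free hydroxyl is tolerated and the carbinol stereocentre is untouched.

Step 4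
Reactants: 8 (R)-mevalonolactone
Product: 9 (3R)-5-(benzyloxy)-3-hydroxy-3-methylpentanoic acid
Conditions: powdered KOH (4 equiv), BnBr (1.3 equiv), toluene, reflux; H2O; cold aq. HCl to pH 3
Reagents that add atoms: potassium hydroxide [K+].[OH-]; benzyl bromide BrCc1ccccc1
Why: Hydroxide opens the δ-lactone and the primary alkoxide is benzylated in a Williamson ether synthesis, while the insoluble carboxylate and the hindered tertiary hydroxyl should stay unalkylated; the quaternary stereocentre takes no part.

Step 5
Reactants: 7 (2S,4E)-hepta-4,6-dien-2-ol; 9 (3R)-5-(benzyloxy)-3-hydroxy-3-methylpentanoic acid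
Product: 10 (2S,4E)-hepta-4,6-dien-2-yl (3R)-5-(benzyloxy)-3-hydroxy-3-methylpentanoate
Conditions: DIC, DMAP (cat.), CH2Cl2, 0 °C to rt
Reagents that add atoms: none
Why: Steglich esterification acylates the unhindered secondary alcohol with retention at the carbinol carbon, and the tertiary hydroxyl of 9 is too hindered to compete.

Step 6
Reactants: 4 3,6-bis(benzyloxy)-2-bromobenzoic acid; 10 (2S,4E)-hepta-4,6-dien-2-yl (3R)-5-(benzyloxy)-3-hydroxy-3-methylpentanoate
Product: 11 (2S,4E)-5-[(3S)-5,8-bis(benzyloxy)-1-oxo-3,4-dihydro-1H-isochromen-3-yl]pent-4-en-2-yl (3R)-5-(benzyloxy)-3-hydroxy-3-methylpentanoate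
Conditions: Pd2(dba)3 (2.5 mol %), t-Bu-PHOX (6 mol %, the enantiomer that delivers the (3S) lactone), K2CO3, DMF, 80 °C
Reagents that add atoms: none
Why: Zerovalent palladium inserts into the C–Br bond of 4, the arylpalladium adds across the terminal vinyl group of 10 with the aryl carbon (the future C4a) on the unsubstituted terminus (C4), and the resulting syn η3-allylpalladium is captured at its proximal terminus (C3) by the tethered carboxylate, which releases zerovalent palladium again. The closest known reaction is the Larock heteroannulation of 1,3-dienes with ortho-halobenzoic acids, and ligand-controlled enantioselective versions of this annulation class are established for related oxygen and nitrogen nucleophiles. Ring B closes in a 6-exo mode with respect to the allyl unit, since attack at C2′ would need an eight-membered ring. The C3 stereocentre is set by the chiral P,N ligand, which selects the diene face in the insertion step, followed by stereospecific anti attack of the carboxylate; the two existing stereocentres are too remote to interfere, so the step is catalyst-controlled. The step needs arylation of the terminal and not the internal alkene (secured by sterics), capture before β-hydride elimination (secured by the allyl stabilisation and the intramolecular nucleophile) and attack by the carboxylate oxygen only (secured by the benzyl ether on the oxygen next to C4a, which would otherwise close a dihydrobenzofuran).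

Step 7
Reactants: 11 (2S,4E)-5-[(3S)-5,8-bis(benzyloxy)-1-oxo-3,4-dihydro-1H-isochromen-3-yl]pent-4-en-2-yl (3R)-5-(benzyloxy)-3-hydroxy-3-methylpentanoate
Product: 12 Aspergimarin C, (2S)-5-[(3R)-5,8-dihydroxy-1-oxo-3,4-dihydro-1H-isochromen-3-yl]pentan-2-yl (3R)-3,5-dihydroxy-3-methylpentanoate
Conditions: H2 (1 atm), 10% Pd/C, EtOAc, rt
Reagents that add atoms: none
Why: Heterogeneous catalytic hydrogenation saturates the disubstituted alkene and hydrogenolysis cleaves the two aryl benzyl ethers and the primary benzyl ether under neutral conditions, so the lactone, the secondary ester and the three stereocentres are untouched (the C3 descriptor changes from S to R only because the priority of the side chain changes).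

Compound list
1 | 2-bromobenzene-1,4-diol (bromohydroquinone) | Oc1ccc(O)c(Br)c1 | starting material
2 | 1,4-bis(benzyloxy)-2-bromobenzene | Brc1cc(OCc2ccccc2)ccc1OCc1ccccc1 | intermediate
3 | [3,6-bis(benzyloxy)-2-bromophenyl]lithium (not isolated) | [Li]c1c(Br)c(OCc2ccccc2)ccc1OCc1ccccc1 | intermediate
4 | 3,6-bis(benzyloxy)-2-bromobenzoic acid | OC(=O)c1c(Br)c(OCc2ccccc2)ccc1OCc1ccccc1 | intermediate
5 | (2S)-pent-4-yn-2-ol | C[C@H](O)CC#C | starting material
6 | (2S,4E)-5-(4,4,5,5-tetramethyl-1,3,2-dioxaborolan-2-yl)pent-4-en-2-ol (not isolated) | C[C@H](O)C/C=C/B1OC(C)(C)C(C)(C)O1 | intermediate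
7 | (2S,4E)-hepta-4,6-dien-2-ol | C[C@H](O)C/C=C/C=C | intermediate
8 | (R)-mevalonolactone, (4R)-4-hydroxy-4-methyloxan-2-one | C[C@@]1(O)CCOC(=O)C1 | starting material
9 | (3R)-5-(benzyloxy)-3-hydroxy-3-methylpentanoic acid | OC(=O)C[C@](C)(O)CCOCc1ccccc1 | intermediate
10 | (2S,4E)-hepta-4,6-dien-2-yl (3R)-5-(benzyloxy)-3-hydroxy-3-methylpentanoate | C=C/C=C/C[C@H](C)OC(=O)C[C@](C)(O)CCOCc1ccccc1 | intermediate
11 | (2S,4E)-5-[(3S)-5,8-bis(benzyloxy)-1-oxo-3,4-dihydro-1H-isochromen-3-yl]pent-4-en-2-yl (3R)-5-(benzyloxy)-3-hydroxy-3-methylpentanoate | C[C@@H](C/C=C/[C@@H]1Cc2c(OCc3ccccc3)ccc(OCc3ccccc3)c2C(=O)O1)OC(=O)C[C@](C)(O)CCOCc1ccccc1 | intermediate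
12 | Aspergimarin C | C[C@@H](CCC[C@@H]1Cc2c(O)ccc(O)c2C(=O)O1)OC(=O)C[C@](C)(O)CCO | target

Total step count: 7. Longest linear sequence: 4 steps (for example steps 1, 2, 6, 7 from 1, or steps 3, 5, 6, 7 from 5).

Steps most likely to fail

Step 6. The hindered arylpalladium may insert into the substituted diene with poor facial selectivity, because the 1,3-disubstituted allyl intermediate cannot exchange its faces; Heck-type β-hydride elimination to a triene and re-ionisation of the allylic lactone are further loss channels. The fallback sets out from 4 and 9, moves the annulation to the simplest diene and joins the chain afterwards. Acid 4 is annulated with buta-1,3-diene (excess, sealed vessel) under the same palladium and ligand system (ligand enantiomer selected anew for the required C3 configuration) to give (3S)-5,8-bis(benzyloxy)-3-ethenyl-3,4-dihydro-1H-isochromen-1-one F1. In this case the allyl intermediate has an unsubstituted terminus, its faces interconvert by π–σ–π isomerisation and the ligand can select at the C–O-forming step. Acid 9 is esterified (DIC, DMAP, CH2Cl2) with commercial (S)-pent-4-en-2-ol F2 to give (2S)-pent-4-en-2-yl (3R)-5-(benzyloxy)-3-hydroxy-3-methylpentanoate F3. Olefin cross-metathesis of F1 with an excess of F3 (second-generation Hoveyda–Grubbs catalyst, CH2Cl2, 40 °C) should bring the route back at 11; any Z isomer converges in step 7.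

Step 7. Hydrogenolysis of the allylic C3–O bond may compete with saturation of the alkene and open the lactone before the double bond is gone. The fallback sets out from 11 and separates the two events. The alkene is first reduced with diimide, generated from 2-nitrobenzenesulfonyl hydrazide and Et3N in CH2Cl2 at rt, which transfers hydrogen in a concerted way and cannot cleave C–O bonds. This should give (2S)-5-[(3R)-5,8-bis(benzyloxy)-1-oxo-3,4-dihydro-1H-isochromen-3-yl]pentan-2-yl (3R)-5-(benzyloxy)-3-hydroxy-3-methylpentanoate F4. Hydrogenolysis of F4 (H2, Pd/C, EtOAc) then returns the route at 12.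

Step 4. Under hot KOH the tertiary hydroxyl may be benzylated as well, or the hydroxy acid may dehydrate or be lost on acidification. The fallback leaves the route at 8, which is replaced by commercial 4-(benzyloxy)but-1-yne F5, and builds the stereocentre de novo. Zirconium-catalysed carboalumination (Me3Al, Cp2ZrCl2, CH2Cl2) and capture of the alkenylalane with paraformaldehyde should give (2E)-5-(benzyloxy)-3-methylpent-2-en-1-ol F6. Sharpless asymmetric epoxidation (Ti(Oi-Pr)4, D-(−)-diethyl tartrate, t-BuOOH, 4 Å molecular sieves, CH2Cl2, −20 °C) should give [(2R,3R)-3-[2-(benzyloxy)ethyl]-3-methyloxiran-2-yl]methanol F7. Hydride delivery to C2 with NaAlH2(OCH2CH2OMe)2 in THF should open the epoxide to (3S)-5-(benzyloxy)-3-methylpentane-1,3-diol F8. Oxidation of the primary alcohol with TEMPO (cat.) and PhI(OAc)2 in aqueous MeCN returns the route at 9.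

Further compounds
F1 | step 6 | (3S)-5,8-bis(benzyloxy)-3-ethenyl-3,4-dihydro-1H-isochromen-1-one | C=C[C@@H]1Cc2c(OCc3ccccc3)ccc(OCc3ccccc3)c2C(=O)O1
F2 | step 6 | (S)-pent-4-en-2-ol | C[C@H](O)CC=C
F3 | step 6 | (2S)-pent-4-en-2-yl (3R)-5-(benzyloxy)-3-hydroxy-3-methylpentanoate | C=CC[C@H](C)OC(=O)C[C@](C)(O)CCOCc1ccccc1
F4 | step 7 | (2S)-5-[(3R)-5,8-bis(benzyloxy)-1-oxo-3,4-dihydro-1H-isochromen-3-yl]pentan-2-yl (3R)-5-(benzyloxy)-3-hydroxy-3-methylpentanoate | C[C@@H](CCC[C@@H]1Cc2c(OCc3ccccc3)ccc(OCc3ccccc3)c2C(=O)O1)OC(=O)C[C@](C)(O)CCOCc1ccccc1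
F5 | step 4 | 4-(benzyloxy)but-1-yne | C#CCCOCc1ccccc1
F6 | step 4 | (2E)-5-(benzyloxy)-3-methylpent-2-en-1-ol | OC/C=C(\C)CCOCc1ccccc1
F7 | step 4 | [(2R,3R)-3-[2-(benzyloxy)ethyl]-3-methyloxiran-2-yl]methanol | OC[C@H]1O[C@]1(C)CCOCc1ccccc1
F8 | step 4 | (3S)-5-(benzyloxy)-3-methylpentane-1,3-diol | OCC[C@](C)(O)CCOCc1ccccc1
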